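The numbers in the tables were generated by integration on assumed constants, and the scatter is random.

Temperature across these flasks runs from −15 °C to 15 °C, so I first ask how far each flask gets in 2.0 h, and then what share of target that gives.

| flask | substrate | target | temperature | remark | time |
|---|---|---|---|---|---|
| theta | 0.50 M | 0.025 M | −8 °C | run made earlier |  |
| zeta | 0.50 M | 0.10 M | 9 °C | run made earlier |  |
| epsilon | 0.75 M | 0.050 M | −8 °C | run made earlier |  |
| autumn | 0.50 M | 0.0500 M | −15 °C |  | 2.0 h |
| midnight | 0.50 M | 0.0500 M | 15 °C |  | 2.0 h |
| summer | 0.50 M | 0.0500 M |  | at −15 °C until 1.0 h, from then on at 15 °C | 2.0 h |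
| spring | 0.50 M | 0.0500 M | 0 °C |  | 2.0 h |

| run | time / min | target / % | side product / % | substrate / % |
|---|---|---|---|---|
| theta | 6.00 | 6.7 | 0 | 98.9 |
| theta | 8.00 | 7.5 | 1.3 | 97.6 |
| theta | 12.0 | 8.8 | 0.6 | 96.2 |
| theta | 20.0 | 14.5 | 1.2 | 91.0 |
| theta | 30.0 | 21.1 | 0.8 | 82.8 |
| theta | 50.0 | 44.5 | 2.6 | 57.2 |
| theta | 80.0 | 81.0 | 3.8 | 20.3 |
| zeta | 2.00 | 30.6 | 1.0 | 89.0 |
| zeta | 2.50 | 33.6 | 0.4 | 85.3 |
| zeta | 4.00 | 44.4 | 1.2 | 74.7 |
| zeta | 6.00 | 59.4 | 1.5 | 57.9 |
| zeta | 10.0 | 87.5 | 3.1 | 28.3 |
| zeta | 15.0 | 106.3 | 5.6 | 8.7 |
| zeta | 25.0 | 114.2 | 5.9 | 0.5 |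
| epsilon | 15.0 | 20.3 | 0.5 | 85.9 |
| epsilon | 30.0 | 46.8 | 1.0 | 57.5 |
| epsilon | 40.0 | 66.8 | 2.4 | 36.7 |
| epsilon | 60.0 | 92.8 | 4.5 | 10.1 |
| epsilon | 80.0 | 99.2 | 5.0 | 2.3 |

(standard deviation of a reading: 0.5 percentage points)

- a species is counted by the substrate in it: one side product counts as two
- the analysis behind the earlier runs scatters by 0.5 percentage points, standard deviation

1. the best flask by share of target in all that became target or side product; "all alike" if 1.5 percentage points covers them all (autumn / midnight / summer / spring / all alike)
2. share of target in all that became target or side product, autumn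
3. share of target in all that became target or side product, midnight
4. share of target in all that became target or side product, summer
5. share of target in all that became target or side product, spring

- In the theta run the substrate goes faster as target grows, which I read as autocatalysis, so I take the growth time τ, the time in which ln(c target / c substrate) rises by one. Substrate left then follows a logistic curve that starts from the charge ratio q = 0.100.
- The readings give τ, scaled to this charge, as 17.8 min at −8 °C and 3.97 min at 9 °C.
- Carrying ln τ straight along temperature, the first rung is midnight, with τ = 2.34 min.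
- Spring comes next, with τ = 8.78 min, and 0.00129 % of the substrate left at the end.
- Autumn is slowest, with τ = 33.0 min. I reckon 22.9 % of autumn's substrate left at the end.
- Summer follows autumn's clock for 1.0 h, and I reckon 68.0 % left at the change. That substrate then meets the warm clock.
- I carry side product per substrate used, f, which reads 5.12 % at −8 °C and 5.93 % at 9 °C, with the scatter of those readings.
- Carried the same way, it becomes 4.82 % at −15 °C and 6.25 % at 15 °C. This is the loss fraction, a selectivity figure.
- With U the substrate used, and counting target as the flask holds it, my share is one minus f·U/(U + q). Putting the conversions back in gives 95.7 % for autumn, 94.3 % for midnight, 94.7 % for summer and 95.0 % for spring.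
- My spread from autumn to midnight is 1.4 percentage points, less than the margin of 1.5 points, so I reckon the flasks alike.
- The forecast says all alike, with 95 % for autumn, 94 % for midnight, 94.4 % for summer and 94.6 % for spring, and its basis differs from mine: “I counted only newly formed target.”
- The flasks give 95.9 % for autumn, 94.7 % for midnight, 95.1 % for summer and 95.3 % for spring, so the answer is all alike, with a spread of 1.2 points, less than the margin.

    substrate + target → 2 target (k = 13.0 /M/h, Ea = 54.0 kJ/mol)
    substrate → target (k = 0.0140 /h, Ea = 85.0 kJ/mol)
    substrate + target → side product (k = 0.350 /M/h, Ea = 59.0 kJ/mol)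
    (constants at 0 °C)

- The neighbour is summer with 0.013 M of target, so q falls to 0.0260. My cold hour then leaves 88.4 % of its substrate for the warm hour, more than the 68.0 % I reckoned for summer, so f blends to 6.08 % and my share is 94.1 %. That flask holds 5.67 % of side product, against 5.44 % in summer, and its share is 94.5 %.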